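**Retrosynthetic overview** (flavanone numbering is used for ring A atoms at every stage)
1. Feature: ring A is a fully substituted phloroglucinol in which the oxygens on C5, C7 and C8a alternate with carbon substituents on C6, C8 (two identical 2-hydroxybenzyl groups) and C4a (the acyl carbon, H until late). A vinylketene plus ynol ether benzannulation delivers exactly this pattern.
2. Ring A is built first (step 6) from a 3-ethoxy-4-benzylcyclobutenone and a silyl ynol ether: C7–C8 and C4a–C8a form in the [2+2] event and C6–C7 in the electrocyclisation. The oxygens emerge differentiated as C7–OH, C8a–OSi and C5–OEt.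
3. Fragments: the cyclobutenone comes from dihydrocoumarin (ketene plus ethoxyacetylene [2+2]); the ynol ether comes from methyl (2-hydroxyphenyl)acetate (Kowalski ynolate, O-silylation). The pendant phenols are carried as benzyl ethers, which tolerate acid chloride formation and the later acid step.
4. Ring C is built second: C4a is acetylated (bromine–lithium exchange, Weinreb amide), and the freed C8a hydroxyl closes the O1–C2 bond by oxa-Michael addition–elimination on an enaminone to give a chromone.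
5. C2 is set last by rhodium-catalysed enantioselective conjugate phenylation of the chromone; BCl3 then removes the benzyl ethers and the chelated C5 ethyl ether.

Key step: step 6

Assumption: the (S)-configured biaryl bisphosphine is taken to deliver phenyl to the Re face of C2 by analogy with rhodium-catalysed 1,4-additions to cyclic enones; if a model chromone shows the opposite sense, the (R)-ligand is used.

**Route**

Step 1
Reactants: 1 dihydrocoumarin
Product: 3 methyl 3-[2-(benzyloxy)phenyl]propanoate, via sodium phenolate ester 2 (not isolated)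
Conditions: NaOMe, MeOH, 0 °C → rt; then BnBr, n-Bu4NI (cat.), 50 °C
Reagents that add atoms: sodium methoxide [Na+].[O-]C; benzyl bromide BrCc1ccccc1
Why: Methoxide should open the aryl lactone by transesterification (driven by formation of the phenoxide), and the phenoxide is then O-benzylated in a Williamson ether synthesis.

Step 2
Reactants: 3 methyl 3-[2-(benzyloxy)phenyl]propanoate
Product: 4 3-[2-(benzyloxy)phenyl]propanoic acid
Conditions: LiOH, THF/MeOH/H2O, rt; then 1 M HCl
Reagents that add atoms: lithium hydroxide [Li+].[OH-]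
Why: Ester saponification should be clean, since the benzyl ether is inert to aqueous base and to brief acidification.

Step 3
Reactants: 4 3-[2-(benzyloxy)phenyl]propanoic acid; 5 ethoxyacetylene
Product: 8 4-[2-(benzyloxy)benzyl]-3-ethoxycyclobut-2-en-1-one (racemic), via acid chloride 6 (not isolated), via ketene 7 (not isolated)
Conditions: (COCl)2, DMF (cat.), CH2Cl2, 0 °C → rt, evaporate; then 5 (3 equiv), Et3N (slow addition), Et2O, 35 °C
Reagents that add atoms: none
Why: Dehydrohalogenation of acid chloride 6 gives monoalkylketene 7, which the electron-rich alkoxyalkyne in excess should trap in a regioselective ketene–alkyne [2+2] cycloaddition (ketene carbonyl carbon to the unsubstituted alkyne carbon), placing the benzyl group at C4 of the cyclobutenone; the new sp3 centre is racemic and is lost on aromatisation.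

Step 4
Reactants: 9 methyl (2-hydroxyphenyl)acetate
Product: 10 methyl [2-(benzyloxy)phenyl]acetate
Conditions: BnBr, K2CO3, acetone, reflux
Reagents that add atoms: benzyl bromide BrCc1ccccc1
Why: Williamson benzylation of the phenol should outpace lactonisation and gives the same protecting group as in the other fragment.

Step 5
Reactants: 10 methyl [2-(benzyloxy)phenyl]acetate
Product: 13 ({3-[2-(benzyloxy)phenyl]prop-1-yn-1-yl}oxy)triisopropylsilane, via dibromo enolate 11 (not isolated), via lithium ynolate 12 (not isolated)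
Conditions: CH2Br2, lithium 2,2,6,6-tetramethylpiperidide, THF, −78 °C; LiN(SiMe3)2; n-BuLi, −78 → 0 °C; i-Pr3SiCl, 0 °C → rt
Reagents that add atoms: dibromomethane BrCBr; chlorotriisopropylsilane CC(C)[Si](Cl)(C(C)C)C(C)C
Why: In this Kowalski ynolate synthesis, dibromomethyllithium should add to the ester at −78 °C faster than it enolises the arylacetate; enolate 11 then undergoes bromine–lithium exchange and 1,2-shift of the benzylic carbon to ynolate 12, which the bulky silyl chloride silylates on oxygen to give an isolable triisopropylsilyl ynol ether.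

Step 6
Reactants: 8 4-[2-(benzyloxy)benzyl]-3-ethoxycyclobut-2-en-1-one; 13 ({3-[2-(benzyloxy)phenyl]prop-1-yn-1-yl}oxy)triisopropylsilane
Product: 18 2,6-bis[2-(benzyloxy)benzyl]-3-ethoxy-5-(triisopropylsilyloxy)phenol, via vinylketene 14 (not isolated), via vinylcyclobutenone 15 (not isolated), via dienylketene 16 (not isolated), via cyclohexadienone 17 (not isolated)
Conditions: toluene (degassed), 80 °C then 110 °C, sealed tube, 13 in slight excess
Reagents that add atoms: none
Why: Heat should open the strained cyclobutenone 8 by conrotatory four-electron electrocyclic cleavage of its C1–C4 bond to vinylketene 14, whose electrophilic ketene carbon (future C7) is attacked by the nucleophilic benzyl-bearing carbon of 13 (future C8) while the ketene α-carbon (future C4a) bonds to the silyloxy carbon (future C8a), so the [2+2] cycloaddition gives 15 with C7–C8 and C4a–C8a in place. A second, reversible four-electron opening of 15 funnels through dienylketene 16 with the vinyl group cis to the ketene, and this closes ring A by a thermally allowed disrotatory six-electron electrocyclisation between C7 and C6, a six-membered carbocyclic closure that re-forms the bond broken in the first opening. Tautomerisation of dienone 17 to phenol 18 makes the cascade irreversible; no stereocentre is formed, and the racemic centre of 8 ends as aromatic C6. The closest known reaction type is the Danheiser benzannulation of cyclobutenones with trialkylsilyloxyalkynes to resorcinol monosilyl ethers, which also covers oxygen-substituted cyclobutenones. The one selectivity needed is the regiochemistry of the ketene–alkyne [2+2] step, and the polarisation of the silyl ynol ether secures it: oxygen lone-pair donation makes the carbon remote from oxygen the nucleophile, matched to the ketene carbonyl carbon, so every ring A carbon receives its substituent without isomers and the three oxygens emerge as free phenol (C7), silyl ether (C8a) and ethyl ether (C5).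

Step 7
Reactants: 18 2,6-bis[2-(benzyloxy)benzyl]-3-ethoxy-5-(triisopropylsilyloxy)phenol
Product: 19 {3-(benzyloxy)-2,4-bis[2-(benzyloxy)benzyl]-5-ethoxyphenoxy}triisopropylsilane
Conditions: NaH, BnBr, n-Bu4NI (cat.), DMF, 0 °C → rt
Reagents that add atoms: benzyl bromide BrCc1ccccc1
Why: Williamson benzylation of the sodium phenoxide masks the C7 hydroxyl, which would otherwise interfere with the organolithium and aminomethylenation steps; the hindered aryl triisopropylsilyl ether should survive NaH.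

Step 8
Reactants: 19 {3-(benzyloxy)-2,4-bis[2-(benzyloxy)benzyl]-5-ethoxyphenoxy}triisopropylsilane
Product: 20 3-(benzyloxy)-2,4-bis[2-(benzyloxy)benzyl]-5-ethoxyphenol
Conditions: n-Bu4NF, THF, 0 °C; aq. NH4Cl
Reagents that add atoms: none
Why: Fluoride should cleave only the aryl silicon–oxygen bond, freeing the C8a hydroxyl that becomes O1.

Step 9
Reactants: 20 3-(benzyloxy)-2,4-bis[2-(benzyloxy)benzyl]-5-ethoxyphenol
Product: 21 3-(benzyloxy)-2,4-bis[2-(benzyloxy)benzyl]-6-bromo-5-ethoxyphenol
Conditions: NBS, CH2Cl2, −78 → −40 °C, dark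
Reagents that add atoms: N-bromosuccinimide O=C1CCC(=O)N1Br
Why: Electrophilic aromatic bromination should occur only at C4a, the single free position of the trioxygenated ring and ortho to the free phenol, which is far more nucleophilic than the monoalkoxy pendant rings.

Step 10
Reactants: 21 3-(benzyloxy)-2,4-bis[2-(benzyloxy)benzyl]-6-bromo-5-ethoxyphenol
Product: 23 1-{4-(benzyloxy)-3,5-bis[2-(benzyloxy)benzyl]-2-ethoxy-6-hydroxyphenyl}ethan-1-one, via dilithio phenolate 22 (not isolated)
Conditions: MeLi, THF, −78 °C; t-BuLi (2 equiv), −78 °C; MeC(O)N(OMe)Me, −78 → 0 °C; aq. NH4Cl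
Reagents that add atoms: N-methoxy-N-methylacetamide CC(=O)N(C)OC
Why: After deprotonation of the phenol, bromine–lithium exchange at −78 °C should outpace benzylic deprotonation, and the ortho-lithiated phenoxide 22 adds once to the Weinreb amide, whose chelated tetrahedral adduct releases the C4a methyl ketone only on work-up.

Step 11
Reactants: 23 1-{4-(benzyloxy)-3,5-bis[2-(benzyloxy)benzyl]-2-ethoxy-6-hydroxyphenyl}ethan-1-one
Product: 25 7-(benzyloxy)-6,8-bis[2-(benzyloxy)benzyl]-5-ethoxy-4H-chromen-4-one, via enaminone 24 (not isolated)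
Conditions: Me2NCH(OMe)2, toluene, 100 °C; then 2 M HCl, CH2Cl2, rt
Reagents that add atoms: N,N-dimethylformamide dimethyl acetal COC(OC)N(C)C
Why: Condensation of the methyl ketone with the formamide acetal gives enaminone 24, and acid should then induce 6-endo oxa-Michael addition of the C8a hydroxyl with loss of dimethylamine, closing ring C as the chromone in a standard chromone synthesis that benzyl and ethyl ethers tolerate.

Step 12
Reactants: 25 7-(benzyloxy)-6,8-bis[2-(benzyloxy)benzyl]-5-ethoxy-4H-chromen-4-one; 26 phenylboronic acid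
Product: 27 (2S)-7-(benzyloxy)-6,8-bis[2-(benzyloxy)benzyl]-5-ethoxy-2-phenyl-2,3-dihydro-4H-chromen-4-one
Conditions: [Rh(OH)(cod)]2 (cat.), (S)-MeO-F12-BIPHEP [(S)-2,2′-bis{bis(3,4,5-trifluorophenyl)phosphino}-6,6′-dimethoxy-1,1′-biphenyl] (cat.), 26 (3 equiv), toluene/H2O, 40 °C
Reagents that add atoms: none
Why: In this Hayashi–Miyaura asymmetric 1,4-addition, transmetalation gives a phenyl complex of monovalent rhodium, the chromone C2=C3 bond inserts with the electron-poor atropisomeric bisphosphine exposing the Re face of C2, and hydrolysis of the oxa-π-allyl rhodium should release the (2S)-flavanone under ligand control, a process established for 5,7-dioxygenated chromones.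

Step 13
Reactants: 27 (2S)-7-(benzyloxy)-6,8-bis[2-(benzyloxy)benzyl]-5-ethoxy-2-phenyl-2,3-dihydro-4H-chromen-4-one
Product: 28 dichamanetin [(2S)-5,7-dihydroxy-6,8-bis(2-hydroxybenzyl)-2-phenyl-2,3-dihydro-4H-chromen-4-one]
Conditions: BCl3, C6HMe5, CH2Cl2, −78 °C; then n-Bu4NI, −78 → 0 °C; then H2O
Reagents that add atoms: none
Why: BCl3 should ionise the three benzyl ethers at low temperature while pentamethylbenzene traps the benzyl cations by Friedel–Crafts alkylation, and the C5 ethyl ether, held in a boron chelate with the C4 carbonyl, is then dealkylated by iodide in an SN2 step; C2 is not involved, and the low temperature guards against retro-oxa-Michael opening.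

**Compound list**
1 | dihydrocoumarin | O=C1CCc2ccccc2O1 | starting material
2 | sodium 2-(3-methoxy-3-oxopropyl)phenolate | [Na+].[O-]c1ccccc1CCC(=O)OC | intermediate
3 | methyl 3-[2-(benzyloxy)phenyl]propanoate | COC(=O)CCc1ccccc1OCc1ccccc1 | intermediate
4 | 3-[2-(benzyloxy)phenyl]propanoic acid | OC(=O)CCc1ccccc1OCc1ccccc1 | intermediate
5 | ethoxyacetylene | C#COCC | starting material
6 | 3-[2-(benzyloxy)phenyl]propanoyl chloride | ClC(=O)CCc1ccccc1OCc1ccccc1 | intermediate
7 | 3-[2-(benzyloxy)phenyl]prop-1-en-1-one (monoalkylketene) | O=C=CCc1ccccc1OCc1ccccc1 | intermediate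
8 | 4-[2-(benzyloxy)benzyl]-3-ethoxycyclobut-2-en-1-one (racemic) | CCOC1=CC(=O)C1Cc1ccccc1OCc1ccccc1 | intermediate
9 | methyl (2-hydroxyphenyl)acetate | COC(=O)Cc1ccccc1O | starting material
10 | methyl [2-(benzyloxy)phenyl]acetate | COC(=O)Cc1ccccc1OCc1ccccc1 | intermediate
11 | lithium 3-[2-(benzyloxy)phenyl]-1,1-dibromoprop-1-en-2-olate | [Li+].[O-]C(Cc1ccccc1OCc1ccccc1)=C(Br)Br | intermediate
12 | lithium 3-[2-(benzyloxy)phenyl]prop-1-yn-1-olate | [Li+].[O-]C#CCc1ccccc1OCc1ccccc1 | intermediate
13 | ({3-[2-(benzyloxy)phenyl]prop-1-yn-1-yl}oxy)triisopropylsilane | CC(C)[Si](OC#CCc1ccccc1OCc1ccccc1)(C(C)C)C(C)C | intermediate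
14 | (3Z)-5-[2-(benzyloxy)phenyl]-3-ethoxypenta-1,3-dien-1-one | O=C=C/C(OCC)=C/Cc1ccccc1OCc1ccccc1 | intermediate
15 | 2-[2-(benzyloxy)benzyl]-4-{(1Z)-3-[2-(benzyloxy)phenyl]-1-ethoxyprop-1-en-1-yl}-3-(triisopropylsilyloxy)cyclobut-2-en-1-one (racemic) | O=C1C(Cc2ccccc2OCc2ccccc2)=C(O[Si](C(C)C)(C(C)C)C(C)C)C1/C(OCC)=C/Cc1ccccc1OCc1ccccc1 | intermediate
16 | (3E,5Z)-2-[2-(benzyloxy)benzyl]-7-[2-(benzyloxy)phenyl]-5-ethoxy-3-(triisopropylsilyloxy)hepta-1,3,5-trien-1-one | O=C=C(Cc1ccccc1OCc1ccccc1)/C(O[Si](C(C)C)(C(C)C)C(C)C)=C\C(OCC)=C\Cc1ccccc1OCc1ccccc1 | intermediate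
17 | 2,6-bis[2-(benzyloxy)benzyl]-5-ethoxy-3-(triisopropylsilyloxy)cyclohexa-2,4-dien-1-one (racemic) | O=C1C(Cc2ccccc2OCc2ccccc2)=C(O[Si](C(C)C)(C(C)C)C(C)C)C=C(OCC)C1Cc1ccccc1OCc1ccccc1 | intermediate
18 | 2,6-bis[2-(benzyloxy)benzyl]-3-ethoxy-5-(triisopropylsilyloxy)phenol | Oc1c(Cc2ccccc2OCc2ccccc2)c(O[Si](C(C)C)(C(C)C)C(C)C)cc(OCC)c1Cc1ccccc1OCc1ccccc1 | intermediate
19 | {3-(benzyloxy)-2,4-bis[2-(benzyloxy)benzyl]-5-ethoxyphenoxy}triisopropylsilane | CCOc1cc(O[Si](C(C)C)(C(C)C)C(C)C)c(Cc2ccccc2OCc2ccccc2)c(OCc2ccccc2)c1Cc1ccccc1OCc1ccccc1 | intermediate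
20 | 3-(benzyloxy)-2,4-bis[2-(benzyloxy)benzyl]-5-ethoxyphenol | CCOc1cc(O)c(Cc2ccccc2OCc2ccccc2)c(OCc2ccccc2)c1Cc1ccccc1OCc1ccccc1 | intermediate
21 | 3-(benzyloxy)-2,4-bis[2-(benzyloxy)benzyl]-6-bromo-5-ethoxyphenol | CCOc1c(Br)c(O)c(Cc2ccccc2OCc2ccccc2)c(OCc2ccccc2)c1Cc1ccccc1OCc1ccccc1 | intermediate
22 | lithium 3-(benzyloxy)-2,4-bis[2-(benzyloxy)benzyl]-5-ethoxy-6-lithiophenolate | [Li+].[Li]c1c([O-])c(Cc2ccccc2OCc2ccccc2)c(OCc2ccccc2)c(Cc2ccccc2OCc2ccccc2)c1OCC | intermediate
23 | 1-{4-(benzyloxy)-3,5-bis[2-(benzyloxy)benzyl]-2-ethoxy-6-hydroxyphenyl}ethan-1-one | CC(=O)c1c(O)c(Cc2ccccc2OCc2ccccc2)c(OCc2ccccc2)c(Cc2ccccc2OCc2ccccc2)c1OCC | intermediate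
24 | (2E)-1-{4-(benzyloxy)-3,5-bis[2-(benzyloxy)benzyl]-2-ethoxy-6-hydroxyphenyl}-3-(dimethylamino)prop-2-en-1-one | CN(C)/C=C/C(=O)c1c(O)c(Cc2ccccc2OCc2ccccc2)c(OCc2ccccc2)c(Cc2ccccc2OCc2ccccc2)c1OCC | intermediate
25 | 7-(benzyloxy)-6,8-bis[2-(benzyloxy)benzyl]-5-ethoxy-4H-chromen-4-one | O=c1ccoc2c(Cc3ccccc3OCc3ccccc3)c(OCc3ccccc3)c(Cc3ccccc3OCc3ccccc3)c(OCC)c12 | intermediate
26 | phenylboronic acid | OB(O)c1ccccc1 | starting material
27 | (2S)-7-(benzyloxy)-6,8-bis[2-(benzyloxy)benzyl]-5-ethoxy-2-phenyl-2,3-dihydro-4H-chromen-4-one | O=C1C[C@@H](c2ccccc2)Oc2c(Cc3ccccc3OCc3ccccc3)c(OCc3ccccc3)c(Cc3ccccc3OCc3ccccc3)c(OCC)c21 | intermediate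
28 | dichamanetin, (2S)-5,7-dihydroxy-6,8-bis(2-hydroxybenzyl)-2-phenyl-2,3-dihydro-4H-chromen-4-one | O=C1C[C@@H](c2ccccc2)Oc2c(Cc3ccccc3O)c(O)c(Cc3ccccc3O)c(O)c21 | target

**Step count**
Total: 13 steps. Longest linear sequence: 11 steps (steps 1–3, then 6–13); the ynol ether branch (steps 4–5) joins at step 6.

**Steps most likely to fail**

Step 6. The vinylogous-ester stabilisation of cyclobutenone 8 may slow its ring opening so much that thermal silyl migration in 13 or oligomerisation of the vinylketene overtakes the cascade. The fallback exchanges the roles of the two oxygenated partners and sets out from acid chloride 6, siloxyalkyne 13 and ethoxyacetylene 5. Ketene 7 (from 6 with Et3N in Et2O) is trapped by 13 in a ketene–ynol ether [2+2] cycloaddition to give 2,4-bis[2-(benzyloxy)benzyl]-3-(triisopropylsilyloxy)cyclobut-2-en-1-one F1. Heating F1 with 5 in toluene, a benzannulation in its alkoxyalkyne mode, should give 2,4-bis[2-(benzyloxy)benzyl]-5-ethoxy-3-(triisopropylsilyloxy)phenol F2, which has the free hydroxyl on C8a and the silyl ether on C7. MOMCl with i-Pr2NEt then gives {2,6-bis[2-(benzyloxy)benzyl]-3-ethoxy-5-(methoxymethoxy)phenoxy}triisopropylsilane F3. n-Bu4NF with BnBr in THF exchanges silyl for benzyl in one pot to give 2-(benzyloxy)-1,3-bis[2-(benzyloxy)benzyl]-4-ethoxy-6-(methoxymethoxy)benzene F4. HCl in MeOH removes the methoxymethyl group, and the sequence comes back to the route at phenol 20.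

Step 12. Insertion of the phenylrhodium species into the electron-rich, 5-alkoxy- and 8-substituted chromone may be slow, so that protodeboronation consumes the boronic acid, or facial discrimination may be insufficient. The fallback sets C2 by C–O bond formation and sets out from ketone 23. C-Acylation of its dianion (LiN(SiMe3)2, Boc2O, THF, −78 °C) gives tert-butyl 3-{4-(benzyloxy)-3,5-bis[2-(benzyloxy)benzyl]-2-ethoxy-6-hydroxyphenyl}-3-oxopropanoate F5. Knoevenagel condensation with benzaldehyde (piperidine, AcOH, toluene, molecular sieves) gives tert-butyl 2-{4-(benzyloxy)-3,5-bis[2-(benzyloxy)benzyl]-2-ethoxy-6-hydroxybenzoyl}-3-phenylprop-2-enoate F6. A 9-amino(9-deoxy)epi-quinidine-derived 3,5-bis(trifluoromethyl)phenyl thiourea (toluene, −25 °C) should catalyse enantioselective 6-endo oxa-Michael closure of this activated acceptor to tert-butyl (2S)-7-(benzyloxy)-6,8-bis[2-(benzyloxy)benzyl]-5-ethoxy-4-oxo-2-phenyl-3,4-dihydro-2H-chromene-3-carboxylate F7; the quinine-derived pseudoenantiomer is used if the sense proves opposite. TsOH·H2O at 80 °C in the same pot removes the ester group, and the sequence comes back to the route at flavanone 27.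

Step 13. The Lewis acid may open the flavanone by retro-oxa-Michael cleavage and so erode the C2 configuration, or cleavage of the primary ethyl ether may stall. The fallback removes the ethyl group before the stereocentre exists and sets out from chromone 25. MgI2·OEt2 in toluene at 70 °C dealkylates only the chelated C5 ether to give 7-(benzyloxy)-6,8-bis[2-(benzyloxy)benzyl]-5-hydroxy-4H-chromen-4-one F8. BnBr with K2CO3 in DMF gives 5,7-bis(benzyloxy)-6,8-bis[2-(benzyloxy)benzyl]-4H-chromen-4-one F9. The conjugate phenylation of step 12 gives (2S)-5,7-bis(benzyloxy)-6,8-bis[2-(benzyloxy)benzyl]-2-phenyl-2,3-dihydro-4H-chromen-4-one F10. Neutral hydrogenolysis (H2, Pd/C, EtOAc) then comes back to the route at dichamanetin 28.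

**Further compounds**
F1 | step 6 | 2,4-bis[2-(benzyloxy)benzyl]-3-(triisopropylsilyloxy)cyclobut-2-en-1-one (racemic) | O=C1C(Cc2ccccc2OCc2ccccc2)=C(O[Si](C(C)C)(C(C)C)C(C)C)C1Cc1ccccc1OCc1ccccc1
F2 | step 6 | 2,4-bis[2-(benzyloxy)benzyl]-5-ethoxy-3-(triisopropylsilyloxy)phenol | Oc1cc(OCC)c(Cc2ccccc2OCc2ccccc2)c(O[Si](C(C)C)(C(C)C)C(C)C)c1Cc1ccccc1OCc1ccccc1
F3 | step 6 | {2,6-bis[2-(benzyloxy)benzyl]-3-ethoxy-5-(methoxymethoxy)phenoxy}triisopropylsilane | COCOc1cc(OCC)c(Cc2ccccc2OCc2ccccc2)c(O[Si](C(C)C)(C(C)C)C(C)C)c1Cc1ccccc1OCc1ccccc1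
F4 | step 6 | 2-(benzyloxy)-1,3-bis[2-(benzyloxy)benzyl]-4-ethoxy-6-(methoxymethoxy)benzene | COCOc1cc(OCC)c(Cc2ccccc2OCc2ccccc2)c(OCc2ccccc2)c1Cc1ccccc1OCc1ccccc1
F5 | step 12 | tert-butyl 3-{4-(benzyloxy)-3,5-bis[2-(benzyloxy)benzyl]-2-ethoxy-6-hydroxyphenyl}-3-oxopropanoate | CCOc1c(C(=O)CC(=O)OC(C)(C)C)c(O)c(Cc2ccccc2OCc2ccccc2)c(OCc2ccccc2)c1Cc1ccccc1OCc1ccccc1
F6 | step 12 | tert-butyl 2-{4-(benzyloxy)-3,5-bis[2-(benzyloxy)benzyl]-2-ethoxy-6-hydroxybenzoyl}-3-phenylprop-2-enoate (alkene geometry as formed) | CCOc1c(C(=O)C(=Cc2ccccc2)C(=O)OC(C)(C)C)c(O)c(Cc2ccccc2OCc2ccccc2)c(OCc2ccccc2)c1Cc1ccccc1OCc1ccccc1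
F7 | step 12 | tert-butyl (2S)-7-(benzyloxy)-6,8-bis[2-(benzyloxy)benzyl]-5-ethoxy-4-oxo-2-phenyl-3,4-dihydro-2H-chromene-3-carboxylate (C3 epimerisable) | O=C1C(C(=O)OC(C)(C)C)[C@@H](c2ccccc2)Oc2c(Cc3ccccc3OCc3ccccc3)c(OCc3ccccc3)c(Cc3ccccc3OCc3ccccc3)c(OCC)c21
F8 | step 13 | 7-(benzyloxy)-6,8-bis[2-(benzyloxy)benzyl]-5-hydroxy-4H-chromen-4-one | O=c1ccoc2c(Cc3ccccc3OCc3ccccc3)c(OCc3ccccc3)c(Cc3ccccc3OCc3ccccc3)c(O)c12
F9 | step 13 | 5,7-bis(benzyloxy)-6,8-bis[2-(benzyloxy)benzyl]-4H-chromen-4-one | O=c1ccoc2c(Cc3ccccc3OCc3ccccc3)c(OCc3ccccc3)c(Cc3ccccc3OCc3ccccc3)c(OCc3ccccc3)c12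
F10 | step 13 | (2S)-5,7-bis(benzyloxy)-6,8-bis[2-(benzyloxy)benzyl]-2-phenyl-2,3-dihydro-4H-chromen-4-one | O=C1C[C@@H](c2ccccc2)Oc2c(Cc3ccccc3OCc3ccccc3)c(OCc3ccccc3)c(Cc3ccccc3OCc3ccccc3)c(OCc3ccccc3)c21
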